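The cyclohexane ring of the hydrindane is cut into two three-carbon units, C6–C7(Br)–C7a and C3a–C4(O)–C5 (octahydroindene numbering), exploiting the 1,4 relationship of the C7 bromide and the C4 carbinol and the anti disposition of bromine and the ring-fusion bond. The key step rejoins the units at both ends in one flask: silver-triggered ionization of an enantioenriched vicinal dibromide gives a bromiranium ion that a tethered silyl enol ether opens at C7a (ring-fusion bond C3a–C7a, cyclopentane closed), and the methyl ketone so formed alkylates C6 through its enolate (C5–C6). The precursor is an open-chain dibromo tosylate bearing the finished bromocyclohexylidene ring.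

Key step: step 14

Remark: ring A is the bromodimethylcyclohexylidene ring; in steps 1, 9 and 11 the enantiomer of the chiral catalyst or ligand is the one that delivers the configuration stated for the product.

Step 1
Reactants: 1 methyl (2E)-3,7-dimethylocta-2,6-dienoate (methyl geranate)
Product: 2 methyl (2E)-5-[(2R)-3,3-dimethyloxiran-2-yl]-3-methylpent-2-enoate
Conditions: D-fructose-derived Shi ketone (30 mol %), Oxone (KHSO5), K2CO3, Bu4NHSO4, MeCN/dimethoxymethane/aq. buffer (pH 10.5), 0 °C
Reagents that add atoms: potassium peroxymonosulfate, [K+].[O-]S(=O)(=O)OO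
Why: Shi epoxidation; the chiral dioxirane should oxidize the electron-rich trisubstituted 6,7-alkene in preference to the conjugated enoate, and its spiro transition state sets the R configuration at the oxirane CH.

Step 2
Reactants: 2 methyl (2E)-5-[(2R)-3,3-dimethyloxiran-2-yl]-3-methylpent-2-enoate
Product: 3 methyl (2E,6S)-6-bromo-7-hydroxy-3,7-dimethyloct-2-enoate
Conditions: Li2NiBr4, THF, 0 → 23 °C; aq. phosphate buffer
Reagents that add atoms: dilithium tetrabromonickelate Li2NiBr4, [Li+].[Li+].[Ni+2].[Br-].[Br-].[Br-].[Br-]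
Why: SN2 opening of the epoxide by soft bromide at the less substituted carbon; inversion turns the R oxirane carbon into the S bromide and leaves the tertiary alcohol.

Step 3
Reactants: 3 methyl (2E,6S)-6-bromo-7-hydroxy-3,7-dimethyloct-2-enoate
Product: 4 methyl (2E,6S)-6-bromo-3,7-dimethyl-7-[(trimethylsilyl)oxy]oct-2-enoate
Conditions: N-(trimethylsilyl)imidazole, CH2Cl2, 23 °C
Reagents that add atoms: N-(trimethylsilyl)imidazole, C[Si](C)(C)n1ccnc1
Why: O-silylation under non-basic conditions; it prevents the bromohydrin from closing back to the epoxide in step 4 and turns the tertiary oxygen into the group that is ionized there.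

Step 4
Reactants: 4 methyl (2E,6S)-6-bromo-3,7-dimethyl-7-[(trimethylsilyl)oxy]oct-2-enoate
Product: 6 methyl (2E)-2-[(4S)-4-bromo-3,3-dimethylcyclohexylidene]acetate, via silyl ketene acetal 5 (not isolated)
Conditions: LDA (LiN(i-Pr)2), TMSCl, THF, −78 °C; solvent change to CH2Cl2; TMSOTf (0.2 equiv), −78 → −40 °C; Et3N quench
Reagents that add atoms: none
Why: Proposed new method: LDA removes a proton of the C3 methyl group (syn to the ester) and TMSCl traps the cross-conjugated dienolate as 5; catalytic TMSOTf then silylates the tertiary silyl ether, which ionizes with anchimeric help of the neighbouring bromine to a configurationally defined bromiranium ion, and the terminal CH2 of the dienolate (γ-carbon, vinylogous Mukaiyama-type reactivity) attacks the tertiary carbon through a chair with equatorial bromine, closing the six-membered ring A while TMSOTf is regenerated and hexamethyldisiloxane is lost; the closest known reaction types are bromiranium-initiated polyene cyclizations that start from enantioenriched bromohydrin derivatives and γ-selective alkylations of silyl dienolates; the C–Br centre is carried over unchanged (S), and the s-trans dienolate should place the ester trans to the attacking CH2 (E).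

Step 5
Reactants: 6 methyl (2E)-2-[(4S)-4-bromo-3,3-dimethylcyclohexylidene]acetate
Product: 7 (2E)-2-[(4S)-4-bromo-3,3-dimethylcyclohexylidene]ethan-1-ol
Conditions: DIBAL-H (i-Bu2AlH, 2.2 equiv), CH2Cl2, −78 °C; aq. potassium sodium tartrate
Reagents that add atoms: none
Why: 1,2-Reduction of the enoate to the allylic alcohol; alkene geometry and the secondary bromide should not be touched at this temperature.

Step 6
Reactants: 7 (2E)-2-[(4S)-4-bromo-3,3-dimethylcyclohexylidene]ethan-1-ol
Product: 9 (3E,5E)-5-[(4S)-4-bromo-3,3-dimethylcyclohexylidene]pent-3-en-2-one, via enal 8 (not isolated)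
Conditions: MnO2 (10 equiv), Ph3P=CHC(O)CH3, CH2Cl2, 40 °C
Reagents that add atoms: 1-(triphenylphosphoranylidene)propan-2-one, CC(=O)C=P(c1ccccc1)(c1ccccc1)c1ccccc1
Why: Tandem allylic oxidation and Wittig reaction; the stabilized ylide should give the E enone, and the base-free medium keeps the exocyclic alkene geometry.

Step 7
Reactants: 10 4-bromobut-1-yne
Product: 12 (2E)-5-bromo-3-methylpent-2-en-1-ol, via alkenylalane 11 (not isolated)
Conditions: AlMe3, Cp2ZrCl2 (0.25 equiv), CH2Cl2, 0 → 23 °C; then n-BuLi, THF, −78 °C; (CH2O)n, −78 → 23 °C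
Reagents that add atoms: trimethylaluminium AlMe3, C[Al](C)C; paraformaldehyde (as formaldehyde), C=O
Why: Negishi carboalumination; methyl and aluminium add syn across the alkyne (methyl to the internal carbon), and hydroxymethylation of the alanate with retention gives the E allylic alcohol.

Step 8
Reactants: 12 (2E)-5-bromo-3-methylpent-2-en-1-ol
Product: 13 {[(2E)-5-bromo-3-methylpent-2-en-1-yl]oxy}(tert-butyl)dimethylsilane
Conditions: TBSCl, imidazole, CH2Cl2, 23 °C
Reagents that add atoms: tert-butyldimethylsilyl chloride, CC(C)(C)[Si](C)(C)Cl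
Why: Standard silyl protection of the primary alcohol so that the bromide can be turned into a Grignard reagent.

Step 9
Reactants: 13 {[(2E)-5-bromo-3-methylpent-2-en-1-yl]oxy}(tert-butyl)dimethylsilane; 9 (3E,5E)-5-[(4S)-4-bromo-3,3-dimethylcyclohexylidene]pent-3-en-2-one
Product: 15 (4R,7E)-4-{(E)-[(4S)-4-bromo-3,3-dimethylcyclohexylidene]methyl}-9-[(tert-butyldimethylsilyl)oxy]-7-methylnon-7-en-2-one, via Grignard reagent 14 (not isolated)
Conditions: Mg, Et2O, 35 °C; then CuBr·SMe2 (5 mol %), Josiphos ligand (6 mol %), t-BuOMe, −75 °C, slow addition of 9; aq. NH4Cl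
Reagents that add atoms: none
Why: Copper-catalysed asymmetric conjugate addition of a Grignard reagent to an acyclic enone; the fully substituted δ-carbon of the dienone should disfavour 1,6-addition, and the chiral ferrocenyl diphosphine controls the face of attack at C4 (R) independently of the remote C–Br centre.

Step 10
Reactants: 15 (4R,7E)-4-{(E)-[(4S)-4-bromo-3,3-dimethylcyclohexylidene]methyl}-9-[(tert-butyldimethylsilyl)oxy]-7-methylnon-7-en-2-one
Product: 16 (4R,7E)-4-{(E)-[(4S)-4-bromo-3,3-dimethylcyclohexylidene]methyl}-9-hydroxy-7-methylnon-7-en-2-one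
Conditions: HF·pyridine, pyridine, THF, 0 °C
Reagents that add atoms: none
Why: Fluoride-mediated cleavage of the primary allylic silyl ether; ketone, alkenes and the secondary bromide are inert.

Step 11
Reactants: 16 (4R,7E)-4-{(E)-[(4S)-4-bromo-3,3-dimethylcyclohexylidene]methyl}-9-hydroxy-7-methylnon-7-en-2-one
Product: 17 (4R,7R,8S)-7,8-dibromo-4-{(E)-[(4S)-4-bromo-3,3-dimethylcyclohexylidene]methyl}-9-hydroxy-7-methylnonan-2-one
Conditions: BrTi(OiPr)3, diethyl 2,2-dibromomalonate, chiral TADDOL-type diol ligand (20 mol %), hexanes/CH2Cl2, 23 °C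
Reagents that add atoms: diethyl 2,2-dibromomalonate, CCOC(=O)C(Br)(Br)C(=O)OCC; bromotitanium triisopropoxide BrTi(OiPr)3, CC(C)O[Ti](Br)(OC(C)C)OC(C)C
Why: Titanium-mediated catalytic enantioselective dibromination of an allylic alcohol; binding of the alkoxide directs anti addition across the E alkene and makes the reaction site-selective over the ring A alkene, and the ligand sets 7R,8S.

Step 12
Reactants: 17 (4R,7R,8S)-7,8-dibromo-4-{(E)-[(4S)-4-bromo-3,3-dimethylcyclohexylidene]methyl}-9-hydroxy-7-methylnonan-2-one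
Product: 18 (2S,3R,6R)-2,3-dibromo-6-{(E)-[(4S)-4-bromo-3,3-dimethylcyclohexylidene]methyl}-3-methyl-8-oxononyl 4-methylbenzenesulfonate
Conditions: TsCl, pyridine, CH2Cl2, 0 °C
Reagents that add atoms: 4-methylbenzenesulfonyl chloride, Cc1ccc(cc1)S(=O)(=O)Cl
Why: Sulfonylation of the primary alcohol; it installs the leaving group for the second ring closure without touching the bromides.

Step 13
Reactants: 18 (2S,3R,6R)-2,3-dibromo-6-{(E)-[(4S)-4-bromo-3,3-dimethylcyclohexylidene]methyl}-3-methyl-8-oxononyl 4-methylbenzenesulfonate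
Product: 19 (2S,3R,6S,7Z)-2,3-dibromo-6-{(E)-[(4S)-4-bromo-3,3-dimethylcyclohexylidene]methyl}-3-methyl-8-[(trimethylsilyl)oxy]non-7-en-1-yl 4-methylbenzenesulfonate
Conditions: TMSOTf, Et3N, CH2Cl2, 0 °C; pentane extraction, used crude
Reagents that add atoms: trimethylsilyl trifluoromethanesulfonate, C[Si](C)(C)OS(=O)(=O)C(F)(F)F
Why: Soft enolization under equilibrating conditions should favour the more substituted, Z-configured silyl enol ether toward C7; the minor methyl-side isomer cannot reach the cationic carbon through a five-membered transition state.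

Step 14
Reactants: 19 (2S,3R,6S,7Z)-2,3-dibromo-6-{(E)-[(4S)-4-bromo-3,3-dimethylcyclohexylidene]methyl}-3-methyl-8-[(trimethylsilyl)oxy]non-7-en-1-yl 4-methylbenzenesulfonate
Product: 21 (3S,3aS,7S,7aS)-7-bromo-3-{(E)-[(4S)-4-bromo-3,3-dimethylcyclohexylidene]methyl}-7a-methyloctahydro-4H-inden-4-one, via cyclopentyl ketone 20 (not isolated)
Conditions: AgOTf (1.1 equiv), 2,6-di-tert-butyl-4-methylpyridine, CH2Cl2, −78 → −40 °C; then THF, KHMDS (KN(SiMe3)2, 2.3 equiv), −78 → 0 °C
Reagents that add atoms: none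
Why: Proposed new method: AgOTf abstracts the tertiary bromide of 19 with anchimeric help of the vicinal secondary bromine, and the resulting bromiranium ion is opened at its tertiary carbon by the tethered silyl enol ether carbon (5-exo for both the enol ether and the bromiranium, anti to bromine, net retention at that carbon), which forms C3a–C7a, closes the cyclopentane and releases TMSOTf; KHMDS then forms the kinetic methyl-side enolate of 20, which displaces the primary tosylate (6-exo-tet, enolendo) to form C5–C6 and close the cyclohexanone. The closest known reaction types are the Lewis-acid- or silver-promoted tert-alkylation of silyl enol ethers by tertiary halides, the stereospecific capture of bromiranium ions generated by ionization of bromohydrin derivatives, and the intramolecular alkylation of ketone enolates. C7 and C7a keep the configurations written into dibromide 17 (bromine untouched at C7, double inversion at C7a), while C3a is set in the first closure by the C3 stereocentre and the new quaternary C7a, the acetyl group taking the all-trans position on the cyclopentane. That trans arrangement makes the second closure give the trans-fused hydrindanone with equatorial bromine. The step needs the enol ether to outrun elimination and the ring A alkene in capturing the cation, which its far higher nucleophilicity and the five-membered transition state should secure, and it needs deprotonation at CH3 and not at C3a–H, which KHMDS at −78 °C should secure.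

Step 15
Reactants: 21 (3S,3aS,7S,7aS)-7-bromo-3-{(E)-[(4S)-4-bromo-3,3-dimethylcyclohexylidene]methyl}-7a-methyloctahydro-4H-inden-4-one
Product: 22 (3S,3aS,4R,7S,7aS)-7-bromo-3-{(E)-[(4S)-4-bromo-3,3-dimethylcyclohexylidene]methyl}-4,7a-dimethyloctahydro-1H-inden-4-ol
Conditions: MeLi, CeCl3 (anhydrous), THF, −78 °C
Reagents that add atoms: methyllithium, [Li]C
Why: 1,2-Addition of a weakly basic organocerium reagent; axial attack is blocked by the syn-axial C7a methyl group, so methyl should enter equatorially and give the axial alcohol (4R), and the low basicity avoids epimerization at C3a and loss of HBr.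

Compound list
1 | methyl (2E)-3,7-dimethylocta-2,6-dienoate | COC(=O)/C=C(\C)CCC=C(C)C | starting material
2 | methyl (2E)-5-[(2R)-3,3-dimethyloxiran-2-yl]-3-methylpent-2-enoate | COC(=O)/C=C(\C)CC[C@H]1OC1(C)C | intermediate
3 | methyl (2E,6S)-6-bromo-7-hydroxy-3,7-dimethyloct-2-enoate | COC(=O)/C=C(\C)CC[C@H](Br)C(C)(C)O | intermediate
4 | methyl (2E,6S)-6-bromo-3,7-dimethyl-7-[(trimethylsilyl)oxy]oct-2-enoate | COC(=O)/C=C(\C)CC[C@H](Br)C(C)(C)O[Si](C)(C)C | intermediate
5 | {[(6S)-6-bromo-1-methoxy-7-methyl-3-methylidene-7-[(trimethylsilyl)oxy]oct-1-en-1-yl]oxy}trimethylsilane | COC(O[Si](C)(C)C)=CC(=C)CC[C@H](Br)C(C)(C)O[Si](C)(C)C | intermediate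
6 | methyl (2E)-2-[(4S)-4-bromo-3,3-dimethylcyclohexylidene]acetate | CC1(C)C/C(=C/C(=O)OC)CC[C@@H]1Br | intermediate
7 | (2E)-2-[(4S)-4-bromo-3,3-dimethylcyclohexylidene]ethan-1-ol | CC1(C)C/C(=C/CO)CC[C@@H]1Br | intermediate
8 | (2E)-2-[(4S)-4-bromo-3,3-dimethylcyclohexylidene]acetaldehyde | CC1(C)C/C(=C/C=O)CC[C@@H]1Br | intermediate
9 | (3E,5E)-5-[(4S)-4-bromo-3,3-dimethylcyclohexylidene]pent-3-en-2-one | CC1(C)C/C(=C/C=C/C(C)=O)CC[C@@H]1Br | intermediate
10 | 4-bromobut-1-yne | C#CCCBr | starting material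
11 | [(1E)-4-bromo-2-methylbut-1-en-1-yl]dimethylalumane | C[Al](C)/C=C(\C)CCBr | intermediate
12 | (2E)-5-bromo-3-methylpent-2-en-1-ol | OC/C=C(\C)CCBr | intermediate
13 | {[(2E)-5-bromo-3-methylpent-2-en-1-yl]oxy}(tert-butyl)dimethylsilane | CC(C)(C)[Si](C)(C)OC/C=C(\C)CCBr | intermediate
14 | {(3E)-5-[(tert-butyldimethylsilyl)oxy]-3-methylpent-3-en-1-yl}magnesium bromide | CC(C)(C)[Si](C)(C)OC/C=C(\C)CC[Mg]Br | intermediate
15 | (4R,7E)-4-{(E)-[(4S)-4-bromo-3,3-dimethylcyclohexylidene]methyl}-9-[(tert-butyldimethylsilyl)oxy]-7-methylnon-7-en-2-one | CC1(C)C/C(=C/[C@@H](CC(C)=O)CC/C(C)=C/CO[Si](C)(C)C(C)(C)C)CC[C@@H]1Br | intermediate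
16 | (4R,7E)-4-{(E)-[(4S)-4-bromo-3,3-dimethylcyclohexylidene]methyl}-9-hydroxy-7-methylnon-7-en-2-one | CC1(C)C/C(=C/[C@@H](CC(C)=O)CC/C(C)=C/CO)CC[C@@H]1Br | intermediate
17 | (4R,7R,8S)-7,8-dibromo-4-{(E)-[(4S)-4-bromo-3,3-dimethylcyclohexylidene]methyl}-9-hydroxy-7-methylnonan-2-one | CC1(C)C/C(=C/[C@@H](CC(C)=O)CC[C@](Br)(C)[C@@H](Br)CO)CC[C@@H]1Br | intermediate
18 | (2S,3R,6R)-2,3-dibromo-6-{(E)-[(4S)-4-bromo-3,3-dimethylcyclohexylidene]methyl}-3-methyl-8-oxononyl 4-methylbenzenesulfonate | CC1(C)C/C(=C/[C@@H](CC(C)=O)CC[C@](Br)(C)[C@@H](Br)COS(=O)(=O)c2ccc(C)cc2)CC[C@@H]1Br | intermediate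
19 | (2S,3R,6S,7Z)-2,3-dibromo-6-{(E)-[(4S)-4-bromo-3,3-dimethylcyclohexylidene]methyl}-3-methyl-8-[(trimethylsilyl)oxy]non-7-en-1-yl 4-methylbenzenesulfonate | CC1(C)C/C(=C/[C@@H](/C=C(/C)O[Si](C)(C)C)CC[C@](Br)(C)[C@@H](Br)COS(=O)(=O)c2ccc(C)cc2)CC[C@@H]1Br | intermediate
20 | (2R)-2-[(1S,2S,3S)-2-acetyl-3-{(E)-[(4S)-4-bromo-3,3-dimethylcyclohexylidene]methyl}-1-methylcyclopentyl]-2-bromoethyl 4-methylbenzenesulfonate | CC1(C)C/C(=C/[C@@H]2CC[C@](C)([C@@H](Br)COS(=O)(=O)c3ccc(C)cc3)[C@H]2C(C)=O)CC[C@@H]1Br | intermediate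
21 | (3S,3aS,7S,7aS)-7-bromo-3-{(E)-[(4S)-4-bromo-3,3-dimethylcyclohexylidene]methyl}-7a-methyloctahydro-4H-inden-4-one | CC1(C)C/C(=C/[C@@H]2CC[C@]3(C)[C@@H](Br)CCC(=O)[C@@H]23)CC[C@@H]1Br | intermediate
22 | (3S,3aS,4R,7S,7aS)-7-bromo-3-{(E)-[(4S)-4-bromo-3,3-dimethylcyclohexylidene]methyl}-4,7a-dimethyloctahydro-1H-inden-4-ol | CC1(C)C/C(=C/[C@@H]2CC[C@]3(C)[C@@H](Br)CC[C@@](C)(O)[C@@H]23)CC[C@@H]1Br | target

Total step count: 15. Longest linear sequence: 13 steps (steps 1–6 and 9–15).

Steps most likely to fail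

1. Step 14 (Proposed new method). The cation may be lost by elimination or by capture through the ring A alkene. Configuration at C7a may erode if the bromiranium ion opens to a free tertiary cation. The base of the second stage may eliminate the bromo tosylate instead of allowing ring closure. The fallback uses known chemistry, sets out from 16 and comes back at 20 and then 21.
   - 16 is bis-silylated (TMSOTf, Et3N, CH2Cl2, 0 °C) to {[(2Z,4S,7E)-4-{(E)-[(4S)-4-bromo-3,3-dimethylcyclohexylidene]methyl}-7-methyl-9-[(trimethylsilyl)oxy]nona-2,7-dien-2-yl]oxy}trimethylsilane F1.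
   - Hg(OTf)2·PhNMe2 (MeCN, −20 °C) activates the trisubstituted alkene for 5-exo attack of the enol ether (mercury-induced cation–olefin cyclization, anti addition, reversible mercuration so that the C3 centre selects the all-trans cyclopentane). Aqueous NaCl then gives [(1R)-1-[(1S,2S,3S)-2-acetyl-3-{(E)-[(4S)-4-bromo-3,3-dimethylcyclohexylidene]methyl}-1-methylcyclopentyl]-2-hydroxyethyl](chloro)mercury F2.
   - Bromodemercuration with retention (Br2, LiBr, pyridine, dark) gives 1-[(1S,2S,5S)-2-[(1R)-1-bromo-2-hydroxyethyl]-5-{(E)-[(4S)-4-bromo-3,3-dimethylcyclohexylidene]methyl}-2-methylcyclopentyl]ethan-1-one F3.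
   - TsCl/pyridine gives 20, which KHMDS closes to 21 as in the second stage of step 14.

2. Step 4 (Proposed new method). The dienolate may attack through its α-carbon instead of the terminal CH2, a cisoid dienolate conformer may scramble the geometry of the new exocyclic alkene, or the tertiary silyl ether may fail to ionize before the ketene acetal is desilylated. The fallback uses known chemistry, sets out from 2 and comes back at 6.
   - 2 is converted (LDA, TMSCl, THF, −78 °C) into {[5-[(2R)-3,3-dimethyloxiran-2-yl]-1-methoxy-3-methylidenepent-1-en-1-yl]oxy}trimethylsilane F4.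
   - MeAlCl2 (CH2Cl2, −78 °C) opens the epoxide at its tertiary carbon with attack of the dienolate CH2 (epoxide-initiated cation–olefin cyclization terminated by an enol silane), giving methyl (2E)-2-[(4R)-4-hydroxy-3,3-dimethylcyclohexylidene]acetate F5.
   - An Appel reaction (CBr4, PPh3, inversion) gives 6.

3. Step 9. The Grignard reagent may add 1,6 instead of 1,4, or the facial selectivity at C4 may be poor on this dienone. The fallback sets out from 7 and comes back at 15.
   - 7 is oxidized in the presence of an auxiliary-bearing ylide (MnO2, 3-[(triphenylphosphoranylidene)acetyl]-(4R)-4-phenyl-1,3-oxazolidin-2-one, CH2Cl2, 40 °C) to (4R)-3-{(2E,4E)-4-[(4S)-4-bromo-3,3-dimethylcyclohexylidene]but-2-enoyl}-4-phenyl-1,3-oxazolidin-2-one F6.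
   - Grignard reagent 14 with CuBr·SMe2 (THF, −40 °C) adds to the chelated s-cis imide from the face opposite the phenyl group, giving (4R)-3-[(3R,6E)-3-{(E)-[(4S)-4-bromo-3,3-dimethylcyclohexylidene]methyl}-8-[(tert-butyldimethylsilyl)oxy]-6-methyloct-6-enoyl]-4-phenyl-1,3-oxazolidin-2-one F7.
   - AlMe3/MeNHOMe·HCl gives (3R,6E)-3-{(E)-[(4S)-4-bromo-3,3-dimethylcyclohexylidene]methyl}-8-[(tert-butyldimethylsilyl)oxy]-N-methoxy-N,6-dimethyloct-6-enamide F8, and MeMgBr gives 15.

Further compounds
F1 | step 14 | {[(2Z,4S,7E)-4-{(E)-[(4S)-4-bromo-3,3-dimethylcyclohexylidene]methyl}-7-methyl-9-[(trimethylsilyl)oxy]nona-2,7-dien-2-yl]oxy}trimethylsilane | CC1(C)C/C(=C/[C@@H](/C=C(/C)O[Si](C)(C)C)CC/C(C)=C/CO[Si](C)(C)C)CC[C@@H]1Br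
F2 | step 14 | [(1R)-1-[(1S,2S,3S)-2-acetyl-3-{(E)-[(4S)-4-bromo-3,3-dimethylcyclohexylidene]methyl}-1-methylcyclopentyl]-2-hydroxyethyl](chloro)mercury | CC1(C)C/C(=C/[C@@H]2CC[C@](C)([C@@H]([Hg]Cl)CO)[C@H]2C(C)=O)CC[C@@H]1Br
F3 | step 14 | 1-[(1S,2S,5S)-2-[(1R)-1-bromo-2-hydroxyethyl]-5-{(E)-[(4S)-4-bromo-3,3-dimethylcyclohexylidene]methyl}-2-methylcyclopentyl]ethan-1-one | CC1(C)C/C(=C/[C@@H]2CC[C@](C)([C@@H](Br)CO)[C@H]2C(C)=O)CC[C@@H]1Br
F4 | step 4 | {[5-[(2R)-3,3-dimethyloxiran-2-yl]-1-methoxy-3-methylidenepent-1-en-1-yl]oxy}trimethylsilane | COC(O[Si](C)(C)C)=CC(=C)CC[C@H]1OC1(C)C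
F5 | step 4 | methyl (2E)-2-[(4R)-4-hydroxy-3,3-dimethylcyclohexylidene]acetate | CC1(C)C/C(=C/C(=O)OC)CC[C@H]1O
F6 | step 9 | (4R)-3-{(2E,4E)-4-[(4S)-4-bromo-3,3-dimethylcyclohexylidene]but-2-enoyl}-4-phenyl-1,3-oxazolidin-2-one | CC1(C)C/C(=C/C=C/C(=O)N2[C@H](c3ccccc3)COC2=O)CC[C@@H]1Br
F7 | step 9 | (4R)-3-[(3R,6E)-3-{(E)-[(4S)-4-bromo-3,3-dimethylcyclohexylidene]methyl}-8-[(tert-butyldimethylsilyl)oxy]-6-methyloct-6-enoyl]-4-phenyl-1,3-oxazolidin-2-one | CC1(C)C/C(=C/[C@@H](CC(=O)N2[C@H](c3ccccc3)COC2=O)CC/C(C)=C/CO[Si](C)(C)C(C)(C)C)CC[C@@H]1Br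
F8 | step 9 | (3R,6E)-3-{(E)-[(4S)-4-bromo-3,3-dimethylcyclohexylidene]methyl}-8-[(tert-butyldimethylsilyl)oxy]-N-methoxy-N,6-dimethyloct-6-enamide | CC1(C)C/C(=C/[C@@H](CC(=O)N(C)OC)CC/C(C)=C/CO[Si](C)(C)C(C)(C)C)CC[C@@H]1Br
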